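**Plan**

- Cuts, in retrosynthetic order: the C4(unit U)–C8(catechin unit) bond; then, in the fisetinidol units T (terminal) and M (middle), the C3–OH/C2–H pair, the C2–aryl bond and the O1–C8a bond. This leaves two 3-arylindan-1-ones, whose C3–C3a bonds and enone C=C bonds lead back to catechin-6-carbaldehyde and two 2-bromo-5-benzyloxyacetophenones.
- Enabling feature: in T and M, O1 of ring C lies between aromatic C8a and C2, so each ring C is a 3-arylindan-1-one (indanone C1 = flavan C2, C3 = C4) plus one oxygen atom. One double Baeyer–Villiger insertion supplies both O1–C8a bonds.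
- Forward order: two aldol condensations give a bis-chalcone; both cyclopentanone rings close in one reductive Heck step; both are expanded to six-membered lactones; the lactones are opened to aryl ketones and re-closed as 4H-chromenes (ring C of T and M), which are hydroborated; global hydrogenolysis; unit U is attached last.
- Stereochemistry: (+)-catechin and (+)-fustin supply C2/C3 of the catechin unit and of U. The chiral bisphosphine on palladium sets C4 of T and M. Syn hydroboration anti to the C4 aryl group relays C4 to C3 and C2. Attack trans to 3-OH sets C4 of U.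

Key step: step 14

Assumption: (S)-3,5-Xyl-MeOBIPHEP is taken to be the ligand antipode that gives the S configuration at both new diarylmethine carbons of 19; the sense would be checked on a simple 2'-bromochalcone and the (R)-ligand used if it is opposite.

**Route**

Step 1
Reactants: 1 (+)-catechin
Product: 2 5,7,3',4'-tetra-O-benzyl-(+)-catechin
Conditions: BnBr (4.4 equiv), K2CO3, DMF, 0 °C → rt
Reagents that add atoms: benzyl bromide, BrCc1ccccc1
Why: Williamson etherification in which carbonate ionises only the four phenols, so the secondary 3-OH and both stereocentres are left alone.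

Step 2
Reactants: 2 5,7,3',4'-tetra-O-benzyl-(+)-catechin
Product: 3 8-bromo-5,7,3',4'-tetra-O-benzyl-(+)-catechin
Conditions: NBS (1.05 equiv), CH2Cl2, −78 °C → rt
Reagents that add atoms: N-bromosuccinimide, O=C1CCC(=O)N1Br
Why: Electrophilic aromatic bromination of the 5,7-dialkoxy ring A, where C8 is the more reactive and less shielded of the two open positions, so one equivalent should stop at the 8-bromide.

Step 3
Reactants: 3 8-bromo-5,7,3',4'-tetra-O-benzyl-(+)-catechin
Product: 4 8-bromo-3,5,7,3',4'-penta-O-benzyl-(+)-catechin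
Conditions: NaH, BnBr, THF–DMF, 0 °C → rt
Reagents that add atoms: benzyl bromide, BrCc1ccccc1
Why: Williamson etherification of the sodium alkoxide caps the last O–H, so that the iminium reagent, the organomagnesium reagents and borane used later meet no acidic hydrogen on this unit.

Step 4
Reactants: 4 8-bromo-3,5,7,3',4'-penta-O-benzyl-(+)-catechin
Product: 6 8-bromo-3,5,7,3',4'-penta-O-benzyl-(+)-catechin-6-carbaldehyde, via iminium chloride 5 (not isolated)
Conditions: POCl3, DMF, 0 → 60 °C; then aq. NaOAc, rt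
Reagents that add atoms: N,N-dimethylformamide, CN(C)C=O; water, O
Why: Vilsmeier–Haack formylation at C6, the only unsubstituted carbon of ring A, which is still activated by two ortho benzyloxy groups and the para ring oxygen while the bromine keeps C8 closed.

Step 5
Reactants: 7 3'-hydroxyacetophenone
Product: 8 3'-(benzyloxy)acetophenone
Conditions: BnBr, K2CO3, acetone, reflux
Reagents that add atoms: benzyl bromide, BrCc1ccccc1
Why: Williamson etherification of the phenol under conditions too mild to enolise the methyl ketone productively.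

Step 6
Reactants: 8 3'-(benzyloxy)acetophenone
Product: 9 1-[5-(benzyloxy)-2-bromophenyl]ethanone
Conditions: NBS, MeCN, rt, dark
Reagents that add atoms: N-bromosuccinimide, O=C1CCC(=O)N1Br
Why: Electrophilic aromatic bromination para to the benzyloxy group (ortho to the acetyl group), the electronically favoured and least hindered activated position; polar, radical-free conditions disfavour α-bromination of the ketone.

Step 7
Reactants: 10 4-bromo-2-hydroxybenzaldehyde
Product: 11 2-(benzyloxy)-4-bromobenzaldehyde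
Conditions: BnBr, K2CO3, DMF, rt
Reagents that add atoms: benzyl bromide, BrCc1ccccc1
Why: Williamson etherification of the acidic salicylaldehyde phenol.

Step 8
Reactants: 11 2-(benzyloxy)-4-bromobenzaldehyde
Product: 12 2-(benzyloxy)-4-bromobenzaldehyde dimethyl acetal
Conditions: HC(OMe)3, TsOH·H2O (cat.), MeOH, rt
Reagents that add atoms: trimethyl orthoformate, COC(OC)OC; methanol, CO
Why: Acid-catalysed acetalisation driven by the orthoformate as water scavenger masks the aldehyde against the organolithium step and the first aldol condensation.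

Step 9
Reactants: 12 2-(benzyloxy)-4-bromobenzaldehyde dimethyl acetal
Product: 14 1-[3-(benzyloxy)-4-(dimethoxymethyl)phenyl]ethanone, via aryllithium 13 (not isolated)
Conditions: n-BuLi, THF, −78 °C; then MeC(O)N(OMe)Me, −78 → 0 °C; aq. NH4Cl
Reagents that add atoms: N-methoxy-N-methylacetamide, CC(=O)N(C)OC
Why: Bromine–lithium exchange at −78 °C outruns benzylic deprotonation, and the aryllithium acylates only once because the chelated tetrahedral adduct survives until work-up (Weinreb ketone synthesis).

Step 10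
Reactants: 14 1-[3-(benzyloxy)-4-(dimethoxymethyl)phenyl]ethanone
Product: 15 1-[5-(benzyloxy)-2-bromo-4-(dimethoxymethyl)phenyl]ethanone
Conditions: NBS, NaHCO3, MeCN, 0 °C → rt, dark
Reagents that add atoms: N-bromosuccinimide, O=C1CCC(=O)N1Br
Why: Electrophilic aromatic bromination para to the benzyloxy group, as in step 6; the acid-free medium keeps the dimethyl acetal intact.

Step 11
Reactants: 6 8-bromo-3,5,7,3',4'-penta-O-benzyl-(+)-catechin-6-carbaldehyde; 15 1-[5-(benzyloxy)-2-bromo-4-(dimethoxymethyl)phenyl]ethanone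
Product: 17 2-(benzyloxy)-5-bromo-4-[(E)-3-(8-bromo-penta-O-benzylcatechin-6-yl)prop-2-enoyl]benzaldehyde, via chalcone dimethyl acetal 16 (not isolated)
Conditions: KOH, EtOH–THF, rt; then 1 M HCl, THF, rt
Reagents that add atoms: water, O
Why: Claisen–Schmidt condensation of the methyl ketone enolate with the non-enolisable aldehyde gives the E-enone after E1cB dehydration, and brief aqueous acid then hydrolyses the dimethyl acetal without touching benzyl ethers or the enone.

Step 12
Reactants: 17 2-(benzyloxy)-5-bromo-4-[(E)-3-(8-bromo-penta-O-benzylcatechin-6-yl)prop-2-enoyl]benzaldehyde; 9 1-[5-(benzyloxy)-2-bromophenyl]ethanone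
Product: 18 (E,E)-bis-chalcone carrying three aryl bromides
Conditions: KOH, EtOH–THF, rt
Reagents that add atoms: none
Why: Second Claisen–Schmidt condensation; the enone already present has no enolisable hydrogen and its β-carbon is shielded by the doubly ortho-substituted aryl group, so the acetophenone enolate should add to the aldehyde and not in a Michael sense.

Step 13
Reactants: 18 (E,E)-bis-chalcone
Product: 19 (3S)-6-(benzyloxy)-5-[(1S)-5-(benzyloxy)-3-oxoindan-1-yl]-3-(8-bromo-3,5,7,3',4'-penta-O-benzylcatechin-6-yl)indan-1-one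
Conditions: Pd(OAc)2 (10 mol %), (S)-3,5-Xyl-MeOBIPHEP (12 mol %), HCO2Na (3 equiv), ethylene glycol–DMF, 80 °C
Reagents that add atoms: none
Why: Double intramolecular asymmetric reductive Heck reaction, in which zerovalent palladium inserts into the two C–Br bonds activated by an ortho acyl group (the electron-rich, doubly ortho-oxygenated C8–Br of the catechin unit should react far more slowly), each aryl–palladium bond adds 5-endo to the enone β-carbon and formate reduces the palladium enolate, the bisphosphine choosing the enone face at both sites so that both diarylmethine centres are set under catalyst control.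

Step 14
Reactants: 19 bis(3-arylindan-1-one)
Product: 20 (4S)-7-(benzyloxy)-6-[(4S)-7-(benzyloxy)-2-oxochroman-4-yl]-4-(8-bromo-3,5,7,3',4'-penta-O-benzylcatechin-6-yl)chroman-2-one
Conditions: mCPBA (6 equiv), Na2HPO4, CH2Cl2, 0 → 40 °C
Reagents that add atoms: 3-chloroperoxybenzoic acid, OOC(=O)c1cccc(Cl)c1
Why: The peracid adds to each ketone to give a Criegee adduct, in which the aromatic carbon C7a migrates from C1 to the proximal peroxide oxygen as 3-chlorobenzoate leaves, so one oxygen atom enters each C7a–C1 bond. The closest known reaction is the Baeyer–Villiger oxidation of indan-1-ones to 3,4-dihydrocoumarins. No ring is closed: each five-membered carbocycle is enlarged to the six-membered lactone by the 1,2-shift, which creates both O1–C8a bonds of units T and M. No stereocentre is formed, and the diarylmethine carbons (indanone C3, lactone C4) are not involved, so their configuration is carried over. The step needs aryl and not methylene migration, which the higher migratory aptitude of an aryl carbon over a primary alkyl carbon provides; the benzyloxy group is only meta to C7a, so the shift is slow, but its sole competitor is the unsubstituted C2 methylene. It also needs the peracid to spare the electron-rich arenes, which the benzyl ethers, the fully substituted ring A of the catechin unit (bromine at C8) and the phosphate buffer should ensure.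

Step 15
Reactants: 20 bis(4-arylchroman-2-one)
Product: 21 bis(N-methoxy-N-methylamide) carrying two free phenols
Conditions: MeNH(OMe)·HCl (5 equiv), iPrMgCl (10 equiv), THF, −20 → 0 °C
Reagents that add atoms: N,O-dimethylhydroxylamine hydrochloride, CNOC.Cl
Why: Aminolysis of the two aryl esters by the magnesium amide opens both lactones to Weinreb amides and releases the phenoxides, which prepares for a single aryl addition that the lactones themselves (aryl esters) would not allow.

Step 16
Reactants: 22 4-bromocatechol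
Product: 23 4-bromo-1,2-bis(benzyloxy)benzene
Conditions: BnBr, K2CO3, DMF, rt
Reagents that add atoms: benzyl bromide, BrCc1ccccc1
Why: Williamson etherification of both phenols.

Step 17
Reactants: 21 bis(N-methoxy-N-methylamide); 23 4-bromo-1,2-bis(benzyloxy)benzene
Product: 25 bis(keto-phenol) carrying two 3,4-bis(benzyloxy)phenyl ketones, via arylmagnesium bromide 24 (not isolated)
Conditions: 23 (6 equiv), Mg, THF, 40 °C; then 21 (1 equiv), THF, 0 °C → rt; aq. NH4Cl
Reagents that add atoms: 4-bromo-1,2-bis(benzyloxy)benzene (a second molecule of 23, since each of the two amides takes up one aryl group), Brc1ccc(OCc2ccccc2)c(OCc2ccccc2)c1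
Why: Grignard addition to each of the two Weinreb amides stops at the ketone because the magnesium-chelated tetrahedral adduct persists until hydrolysis, so two molecules of 24 are built into 25 while two more are protonated by the phenols, and the aryl bromide at C8 does not exchange with an arylmagnesium halide.

Step 18
Reactants: 25 bis(keto-phenol)
Product: 26 bis(flav-2-ene), both units 7-(benzyloxy)-2-[3,4-bis(benzyloxy)phenyl]-4-aryl-4H-chromenes
Conditions: PPTS (cat.), 4 Å molecular sieves, toluene, 60 °C, argon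
Reagents that add atoms: none
Why: Acid-catalysed cyclodehydration in which each phenol adds to its ketone (6-exo-trig hemiketal formation) and the hemiketal loses water through the aryl-stabilised oxocarbenium ion to the conjugated enol ether; this closes ring C of T and M, and the weak acid should not protonate the electron-rich C4 aryl groups.

Step 19
Reactants: 26 bis(flav-2-ene)
Product: 28 undeca-O-benzyl 8-bromo trimer carrying free 3-OH in units T and M, via bis(alkylborane) 27 (not isolated)
Conditions: BH3·THF (6 equiv), THF, 0 °C → rt; then NaOH, H2O2, 0 °C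
Reagents that add atoms: hydrogen peroxide, OO
Why: Hydroboration–oxidation of the two cyclic enol ethers, in which boron adds to C3 (β to O1 and remote from the C2 aryl group) and hydrogen to C2 on the same face, opposite the pseudo-axial C4 aryl group, and oxidation with retention places 3-OH trans to both the C2 and C4 aryl groups, as in hydroborations of 1-aryl glycals.

Step 20
Reactants: 28 undeca-O-benzyl 8-bromo trimer
Product: 29 fisetinidol-(4α→6)-fisetinidol-(4α→6)-catechin
Conditions: H2 (1 atm), Pd(OH)2/C, Et3N (2 equiv), THF–MeOH–H2O, rt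
Reagents that add atoms: none
Why: Hydrogenolysis of the eleven benzyl ethers and hydrodebromination at C8 over Pd(OH)2/C, with triethylamine taking up HBr so that the polyphenol is not exposed to acid; the cyclic benzylic C2–O1 bonds are known to survive these conditions in flavan-3-ols.

Step 21
Reactants: 30 (+)-fustin
Product: 31 (+)-mollisacacidin, (2R,3S,4R)-flavan-3,3',4,4',7-pentaol
Conditions: NaBH4, EtOH, 0 °C → rt
Reagents that add atoms: none
Why: Borohydride reduction of the dihydroflavonol ketone should give mainly the 3,4-trans diol; the C4 configuration is irrelevant because step 22 ionises this centre.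

Step 22
Reactants: 29 fisetinidol-(4α→6)-fisetinidol-(4α→6)-catechin; 31 (+)-mollisacacidin
Product: 32 target tetraflavanoid
Conditions: 29 (1.2 equiv), 0.1 M aq. HCl–1,4-dioxane, 25 °C, argon
Reagents that add atoms: none
Why: Acid ionises the benzylic 4-OH of 31 to a C4 cation stabilised by O1 and the para 7-OH, which is captured in a Friedel–Crafts alkylation by C8 of the catechin unit, the only free carbon of the sole phloroglucinol-type ring in 29; attack opposite the 3-OH should favour the 3,4-trans (4α) bond, the C4 epimer being removed by chromatography.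

**Compound list**

1 | (+)-catechin, (2R,3S) | Oc1cc(O)c2c(c1)O[C@H](c1ccc(O)c(O)c1)[C@@H](O)C2 | starting material
2 | 5,7,3',4'-tetra-O-benzyl-(+)-catechin | c9ccccc9COc1cc(OCc9ccccc9)c2c(c1)O[C@H](c1ccc(OCc9ccccc9)c(OCc9ccccc9)c1)[C@@H](O)C2 | intermediate
3 | 8-bromo-5,7,3',4'-tetra-O-benzyl-(+)-catechin | c9ccccc9COc1cc(OCc9ccccc9)c2c(c1Br)O[C@H](c1ccc(OCc9ccccc9)c(OCc9ccccc9)c1)[C@@H](O)C2 | intermediate
4 | 8-bromo-3,5,7,3',4'-penta-O-benzyl-(+)-catechin | c9ccccc9COc1cc(OCc9ccccc9)c2c(c1Br)O[C@H](c1ccc(OCc9ccccc9)c(OCc9ccccc9)c1)[C@@H](OCc9ccccc9)C2 | intermediate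
5 | C6 dimethyliminium chloride of 4 (not isolated) | C[N+](C)=Cc1c(OCc9ccccc9)c2c(c(Br)c1OCc9ccccc9)O[C@H](c1ccc(OCc9ccccc9)c(OCc9ccccc9)c1)[C@@H](OCc9ccccc9)C2.[Cl-] | intermediate
6 | 8-bromo-3,5,7,3',4'-penta-O-benzyl-(+)-catechin-6-carbaldehyde | O=Cc1c(OCc9ccccc9)c2c(c(Br)c1OCc9ccccc9)O[C@H](c1ccc(OCc9ccccc9)c(OCc9ccccc9)c1)[C@@H](OCc9ccccc9)C2 | intermediate
7 | 3'-hydroxyacetophenone | CC(=O)c1cccc(O)c1 | starting material
8 | 3'-(benzyloxy)acetophenone | CC(=O)c1cccc(OCc2ccccc2)c1 | intermediate
9 | 1-[5-(benzyloxy)-2-bromophenyl]ethanone | CC(=O)c1cc(OCc2ccccc2)ccc1Br | intermediate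
10 | 4-bromo-2-hydroxybenzaldehyde | O=Cc1ccc(Br)cc1O | starting material
11 | 2-(benzyloxy)-4-bromobenzaldehyde | O=Cc1ccc(Br)cc1OCc1ccccc1 | intermediate
12 | 2-(benzyloxy)-4-bromobenzaldehyde dimethyl acetal | COC(OC)c1ccc(Br)cc1OCc1ccccc1 | intermediate
13 | [3-(benzyloxy)-4-(dimethoxymethyl)phenyl]lithium (not isolated) | [Li]c1ccc(C(OC)OC)c(OCc2ccccc2)c1 | intermediate
14 | 1-[3-(benzyloxy)-4-(dimethoxymethyl)phenyl]ethanone | CC(=O)c1ccc(C(OC)OC)c(OCc2ccccc2)c1 | intermediate
15 | 1-[5-(benzyloxy)-2-bromo-4-(dimethoxymethyl)phenyl]ethanone | CC(=O)c1cc(OCc2ccccc2)c(C(OC)OC)cc1Br | intermediate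
16 | (E)-1-[5-(benzyloxy)-2-bromo-4-(dimethoxymethyl)phenyl]-3-(8-bromo-penta-O-benzylcatechin-6-yl)prop-2-en-1-one (not isolated) | COC(OC)c1cc(Br)c(cc1OCc9ccccc9)C(=O)/C=C/c1c(OCc9ccccc9)c2c(c(Br)c1OCc9ccccc9)O[C@H](c1ccc(OCc9ccccc9)c(OCc9ccccc9)c1)[C@@H](OCc9ccccc9)C2 | intermediate
17 | 2-(benzyloxy)-5-bromo-4-[(E)-3-(8-bromo-penta-O-benzylcatechin-6-yl)prop-2-enoyl]benzaldehyde | O=Cc1cc(Br)c(cc1OCc9ccccc9)C(=O)/C=C/c1c(OCc9ccccc9)c2c(c(Br)c1OCc9ccccc9)O[C@H](c1ccc(OCc9ccccc9)c(OCc9ccccc9)c1)[C@@H](OCc9ccccc9)C2 | intermediate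
18 | (E,E)-bis-chalcone: 17 with its formyl group condensed to (E)-CH=CH–C(=O)–[5-(benzyloxy)-2-bromophenyl] | c9ccccc9COc1ccc(Br)c(c1)C(=O)/C=C/c1cc(Br)c(cc1OCc9ccccc9)C(=O)/C=C/c1c(OCc9ccccc9)c2c(c(Br)c1OCc9ccccc9)O[C@H](c1ccc(OCc9ccccc9)c(OCc9ccccc9)c1)[C@@H](OCc9ccccc9)C2 | intermediate
19 | (3S)-6-(benzyloxy)-5-[(1S)-5-(benzyloxy)-3-oxoindan-1-yl]-3-(8-bromo-penta-O-benzylcatechin-6-yl)indan-1-one | c9ccccc9COc1ccc2c(c1)C(=O)C[C@@H]2c1cc2c(cc1OCc9ccccc9)C(=O)C[C@@H]2c1c(OCc9ccccc9)c2c(c(Br)c1OCc9ccccc9)O[C@H](c1ccc(OCc9ccccc9)c(OCc9ccccc9)c1)[C@@H](OCc9ccccc9)C2 | intermediate (key-step precursor)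
20 | (4S)-7-(benzyloxy)-6-[(4S)-7-(benzyloxy)-2-oxochroman-4-yl]-4-(8-bromo-penta-O-benzylcatechin-6-yl)chroman-2-one | c9ccccc9COc1ccc2c(c1)OC(=O)C[C@@H]2c1cc2c(cc1OCc9ccccc9)OC(=O)C[C@@H]2c1c(OCc9ccccc9)c2c(c(Br)c1OCc9ccccc9)O[C@H](c1ccc(OCc9ccccc9)c(OCc9ccccc9)c1)[C@@H](OCc9ccccc9)C2 | intermediate (key-step product)
21 | bis(N-methoxy-N-methylamide): both lactones of 20 opened to 3,3-diarylpropanamides carrying free ortho phenols, diarylmethine carbons as in 20 | c9ccccc9COc1ccc(c(O)c1)[C@H](CC(=O)N(C)OC)c1cc(c(O)cc1OCc9ccccc9)[C@H](CC(=O)N(C)OC)c1c(OCc9ccccc9)c2c(c(Br)c1OCc9ccccc9)O[C@H](c1ccc(OCc9ccccc9)c(OCc9ccccc9)c1)[C@@H](OCc9ccccc9)C2 | intermediate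
22 | 4-bromocatechol | Oc1ccc(Br)cc1O | starting material
23 | 4-bromo-1,2-bis(benzyloxy)benzene | Brc1ccc(OCc2ccccc2)c(OCc2ccccc2)c1 | intermediate
24 | [3,4-bis(benzyloxy)phenyl]magnesium bromide (not isolated) | Br[Mg]c1ccc(OCc2ccccc2)c(OCc2ccccc2)c1 | intermediate
25 | bis(keto-phenol): 21 with each amide replaced by a 3,4-bis(benzyloxy)phenyl ketone | c9ccccc9COc1ccc(c(O)c1)[C@H](CC(=O)c1ccc(OCc9ccccc9)c(OCc9ccccc9)c1)c1cc(c(O)cc1OCc9ccccc9)[C@H](CC(=O)c1ccc(OCc9ccccc9)c(OCc9ccccc9)c1)c1c(OCc9ccccc9)c2c(c(Br)c1OCc9ccccc9)O[C@H](c1ccc(OCc9ccccc9)c(OCc9ccccc9)c1)[C@@H](OCc9ccccc9)C2 | intermediate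
26 | bis(flav-2-ene): units T and M as 7-(benzyloxy)-2-[3,4-bis(benzyloxy)phenyl]-4H-chromenes, C4 configurations as in 20 | c9ccccc9COc1ccc2c(c1)OC(c1ccc(OCc9ccccc9)c(OCc9ccccc9)c1)=C[C@@H]2c1cc2c(cc1OCc9ccccc9)OC(c1ccc(OCc9ccccc9)c(OCc9ccccc9)c1)=C[C@@H]2c1c(OCc9ccccc9)c2c(c(Br)c1OCc9ccccc9)O[C@H](c1ccc(OCc9ccccc9)c(OCc9ccccc9)c1)[C@@H](OCc9ccccc9)C2 | intermediate
27 | bis(C3-alkylborane) adduct of 26, drawn as the monoalkylboranes (not isolated) | c9ccccc9COc1ccc2c(c1)O[C@H](c1ccc(OCc9ccccc9)c(OCc9ccccc9)c1)[C@@H](B)[C@@H]2c1cc2c(cc1OCc9ccccc9)O[C@H](c1ccc(OCc9ccccc9)c(OCc9ccccc9)c1)[C@@H](B)[C@@H]2c1c(OCc9ccccc9)c2c(c(Br)c1OCc9ccccc9)O[C@H](c1ccc(OCc9ccccc9)c(OCc9ccccc9)c1)[C@@H](OCc9ccccc9)C2 | intermediate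
28 | 7,3',4'-tri-O-benzylfisetinidol-(4α→6)-7,3',4'-tri-O-benzylfisetinidol-(4α→6)-8-bromo-3,5,7,3',4'-penta-O-benzylcatechin (both upper units 2R, 2,3-trans-3,4-trans) | c9ccccc9COc1ccc2c(c1)O[C@H](c1ccc(OCc9ccccc9)c(OCc9ccccc9)c1)[C@@H](O)[C@@H]2c1cc2c(cc1OCc9ccccc9)O[C@H](c1ccc(OCc9ccccc9)c(OCc9ccccc9)c1)[C@@H](O)[C@@H]2c1c(OCc9ccccc9)c2c(c(Br)c1OCc9ccccc9)O[C@H](c1ccc(OCc9ccccc9)c(OCc9ccccc9)c1)[C@@H](OCc9ccccc9)C2 | intermediate
29 | fisetinidol-(4α→6)-fisetinidol-(4α→6)-catechin | Oc1ccc2c(c1)O[C@H](c1ccc(O)c(O)c1)[C@@H](O)[C@@H]2c1cc2c(cc1O)O[C@H](c1ccc(O)c(O)c1)[C@@H](O)[C@@H]2c1c(O)c2c(cc1O)O[C@H](c1ccc(O)c(O)c1)[C@@H](O)C2 | intermediate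
30 | (+)-fustin, (2R,3R) | Oc1ccc2c(c1)O[C@H](c1ccc(O)c(O)c1)[C@@H](O)C2=O | starting material
31 | (+)-mollisacacidin, (2R,3S,4R)-2,3-trans-3,4-trans-flavan-3,3',4,4',7-pentaol | Oc1ccc2c(c1)O[C@H](c1ccc(O)c(O)c1)[C@@H](O)[C@@H]2O | intermediate
32 | CNP0263622.1: catechin carrying fisetinidol-(4α→6)-fisetinidol-(4α→) at C6 and fisetinidol-(4α→) at C8 | Oc1ccc2c(c1)O[C@H](c1ccc(O)c(O)c1)[C@@H](O)[C@@H]2c1cc2c(cc1O)O[C@H](c1ccc(O)c(O)c1)[C@@H](O)[C@@H]2c1c(O)c2c(c([C@@H]3c4ccc(O)cc4O[C@H](c4ccc(O)c(O)c4)[C@H]3O)c1O)O[C@H](c1ccc(O)c(O)c1)[C@@H](O)C2 | target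

**Step count and risks**

Total: 22 steps. Longest linear sequence: 14 steps (from 1 through steps 1–4, 11–15, 17–20 and 22; the branch from 10 through steps 7–15, 17–20 and 22 is equally long).

Steps most likely to fail:

1. Step 13, double ring closure. The 5-endo insertion at the enone β-carbon that carries the doubly ortho-benzyloxylated catechin ring may be slow. Formate could then reduce the aryl–palladium bond before it inserts, palladium could begin to insert into the C8–Br bond, and facial control at the hindered site could erode. The fallback moves the ring closure from palladium/hydride to rhodium/boron chemistry. Setting out from 18, Miyaura borylation of the two acyl-activated bromides (B2pin2, KOAc, Pd(dppf)Cl2, dioxane, 80 °C) would give the bis(pinacolboronate) bis-chalcone F1. With [RhCl(cod)]2, BINAP (of the sense that gives the S configuration at both new centres) and aqueous K3PO4 in dioxane at 60 °C, monovalent rhodium would transmetalate, add each aryl group 1,4 to its enone and be released by protonation of the rhodium enolate. This needs no hydride source and comes back to the route at 19.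

2. Step 14, double oxygen insertion. Migration of an aryl carbon that has only a meta alkoxy group may be slow. Over long reaction times methylene migration and peracid attack on the benzyloxy arenes could then compete. The fallback replaces the peracid path by a hydroperoxide rearrangement. Setting out from 19, NaBH4 in THF–MeOH would give the bis(indan-1-ol) F2 (carbinol epimers are of no consequence). Treatment with 50 % H2O2 and catalytic H2SO4 in CH2Cl2 at 0 °C would convert the benzylic alcohols into hydroperoxides, which under the same acid undergo the Hock rearrangement (aryl migration to oxygen, water capture of the oxocarbenium ion) to the bis(chroman-2-ol) F3. Oxidation of the lactols with Ag2CO3 on Celite in toluene would return to the route at 20.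

3. Step 22, final interflavanyl bond. Under protic acid the diol can condense with itself, the cation can alkylate the less reactive resorcinol-type rings on prolonged exposure, and discrimination between the two faces of C4 may be modest. The fallback generates the cation stoichiometrically under non-acidic conditions. Setting out from 31, phenylmethanethiol and acetic acid in ethanol at reflux would give 4-(benzylsulfanyl)fisetinidol F4. AgBF4 in THF at 0 °C in the presence of 29 would then abstract the thioether and release the same C4 cation at low temperature, where attack trans to the 3-OH is better differentiated. This comes back to the route at 32.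

Further compounds
F1 | step 13 | bis(pinacolboronate) bis-chalcone: 18 with both acyl-flanked bromides replaced by 4,4,5,5-tetramethyl-1,3,2-dioxaborolan-2-yl | c9ccccc9COc1ccc(B3OC(C)(C)C(C)(C)O3)c(c1)C(=O)/C=C/c1cc(B3OC(C)(C)C(C)(C)O3)c(cc1OCc9ccccc9)C(=O)/C=C/c1c(OCc9ccccc9)c2c(c(Br)c1OCc9ccccc9)O[C@H](c1ccc(OCc9ccccc9)c(OCc9ccccc9)c1)[C@@H](OCc9ccccc9)C2
F2 | step 14 | bis(indan-1-ol): 19 with both ketones reduced, carbinol centres as epimer mixtures | c9ccccc9COc1ccc2c(c1)C(O)C[C@@H]2c1cc2c(cc1OCc9ccccc9)C(O)C[C@@H]2c1c(OCc9ccccc9)c2c(c(Br)c1OCc9ccccc9)O[C@H](c1ccc(OCc9ccccc9)c(OCc9ccccc9)c1)[C@@H](OCc9ccccc9)C2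
F3 | step 14 | bis(chroman-2-ol): lactol analogue of 20, anomeric centres as mixtures | c9ccccc9COc1ccc2c(c1)OC(O)C[C@@H]2c1cc2c(cc1OCc9ccccc9)OC(O)C[C@@H]2c1c(OCc9ccccc9)c2c(c(Br)c1OCc9ccccc9)O[C@H](c1ccc(OCc9ccccc9)c(OCc9ccccc9)c1)[C@@H](OCc9ccccc9)C2
F4 | step 22 | 4-(benzylsulfanyl)fisetinidol, 3,4-trans epimer drawn (either C4 epimer serves) | Oc1ccc2c(c1)O[C@H](c1ccc(O)c(O)c1)[C@@H](O)[C@@H]2SCc1ccccc1
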